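# Total synthesis proposal for Hansfordiol A (9)

## Analysis of the target

Hansfordiol A (9) is (S)-5-(16-hydroxyheptadecyl)benzene-1,3-diol, C23H40O3. Its only ring is a benzene ring with hydroxyl groups at C1 and C3. Ring carbon C5 carries an unbranched seventeen-carbon chain, numbered here C1′ (benzylic) to C17′ (methyl).

The only stereocentre is C16′, a methyl/n-alkyl carbinol of S configuration. It has no stereochemical partner and lies sixteen bonds from the ring, so nothing else in the molecule can control it. Its two carbon substituents, CH3 and CH2R, are so alike that a late reduction of a C16′ ketone by a chemical catalyst would discriminate poorly. The centre is therefore better brought in intact.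

Sensitive groups are few: the electron-rich 1,3-dihydroxyarene (oxidation, electrophiles at C2, C4 and C6) and the secondary alcohol.

The difficulty is one of topology. Fifteen consecutive methylene groups, C1′–C15′, separate the two functional ends without offering a handle, so a conventional plan needs a long α,ω-differentiated linker. In addition, ring carbon C5 is the one position that the innate reactivity of the ring never addresses.

The same feature is the invitation taken here. The C1′–C15′ segment has no branch, no heteroatom and no second acidic site, and it is closed at one end by the C16′–O group. A triple bond placed anywhere in it can therefore be walked along the chain by base, and only towards C1′.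

## Retrosynthetic reasoning

**9 ⇒ 8.** No skeletal bond is cut. 9 is traced back to the aryl alkyne 8, which already holds all 23 skeletal carbons, the C16′ stereocentre, a C1′≡C2′ triple bond and two benzyl ethers. Saturation of the triple bond and release of both phenols respond to the same heterogeneous hydrogenation. The unsaturation left by C–C bond formation and the phenol protection therefore cost one step together. The forward reaction must leave the C16′–O bond alone, which it should, since that alcohol is neither benzylic nor allylic.

**8 ⇒ 6 + 7.** The bond between ring carbon C5 and C1′ is cut. Electrophilic chemistry on the 1,3-dioxygenated ring goes to C2, C4 and C6, never to C5, so the 1,3,5-pattern is bought as the 5-bromide 7. An sp–sp2 coupling is chosen because the terminal alkyne 6 is itself the nucleophile and needs no extra activation step. The forward reaction has to tolerate the free secondary alcohol.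

**6 ⇒ 4 (key step).** No bond of the skeleton is cut. The triple bond is moved back from C1′≡C2′ to C13′≡C14′.

- 6 is a 1,16-difunctional chain of the kind that normally needs a desymmetrised linker.
- Its isomer 4 is one step away from two monofunctional commodity chemicals.
- The forward reaction has to carry the unsaturation over twelve positions, against the thermodynamic order of neutral alkynes, in one direction only and without touching C16′.
- One triple bond thereby serves twice: first as the nucleophile that attaches the stereocentre, then, at the other end of the chain, as the nucleophile that attaches the ring.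
- "Base-mediated zipper isomerisation of 4" is not the sentence with which this target would normally be opened.

**4 ⇒ 1 + 2 (through 3).** The C14′–C15′ bond is cut. This places the alkyne two carbons from the carbinol, so that the three-carbon unit C15′–C17′ with its oxygen and configuration is exactly the epoxide 2. The remaining fourteen carbons are the terminal alkyne 1. The acetylide 3 has to attack the CH2 terminus of 2. The C–O bond at the stereocentre stays intact, and the S configuration of 2 becomes that of 9.

## Alternatives that were turned down

**Alternative 1:** the textbook route. The C1′=C2′ bond next to the ring (olefination) and the C14′–C15′ bond (epoxide opening) are cut.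

- Forward key step: Wittig olefination of 3,5-bis(benzyloxy)benzaldehyde A1 with the ylide of [(15S)-15-hydroxyhexadecyl]triphenylphosphonium bromide A2. This gives the styrene A3, whose double-bond geometry is irrelevant, and A3 is hydrogenated as in step 4.
- Why turned down: A2 hides the whole problem. Its thirteen-carbon segment between the epoxide-derived carbons and phosphorus must come from an odd-numbered α,ω-difunctional linker. The two like ends of that linker are told apart only statistically and with a protecting group.
- After that come organometal formation, opening of 2, deprotection, halogenation and salt formation. That makes seven to eight steps, most of them bookkeeping.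
- The ylide also has to be generated beside a free or protected hydroxyl group.
- The olefination itself contributes nothing to the 1,16-relationship.

**Alternative 2:** C14′–C15′ is cut as a union of two radicals.

- Forward key step: a mixed Kolbe electrolysis, or its nickel-electrocatalytic doubly decarboxylative version with redox-active esters. The partners are 15-[3,5-bis(benzyloxy)phenyl]-15-oxopentadecanoic acid A4 (from 7 and a commercial C15 macrolactone by aryl-metal addition and oxidation) and (3S)-3-[(tert-butyldimethylsilyl)oxy]butanoic acid A5. The product is the ketone A6.
- Attraction: the union is traceless, which suits a chain without functionality.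
- Why turned down:
  - Two primary radicals of like polarity cross-couple only statistically, so one acid is sacrificed in excess and two homodimers must be removed.
  - A benzyloxyarene is oxidised more easily than a carboxylate under Kolbe conditions, so the anodic version would attack the ring. The reductive version costs two activation steps.
  - The C1′ ketone and the silyl ether still have to go.
  - The outcome is eight or nine steps for a bond that 3 and 2 form in one.

**Alternative 3:** the chain is made from a ring. C1′–C15′ is the perimeter of a fifteen-membered carbocycle.

- Forward key step: 1-[3,5-bis(benzyloxy)phenyl]cyclopentadecan-1-ol A7 (from 7 and the commercial C15 macrocyclic ketone) is converted into its alkoxy radical by proton-coupled electron transfer, with the dialkoxyarene as built-in redox antenna.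
- β-Scission of the ring bond C1′–C15′ then gives an aryl ketone and a C15′ primary radical. This radical is captured at nickel by an acetyl donor to give the 1,16-dione A8.
- Enzymatic reduction at C16′ and hydrogenolysis at C1′ would finish the route.
- Why turned down:
  - The scission gains no strain relief in a large ring.
  - The capture of the distal radical by an acetyl unit has no close analogue for such rings.
  - The benzylic C–H bonds of the ether groups are ready hydrogen donors for that radical.
  - The stereocentre is deferred to a methyl/n-alkyl ketone that only an enzyme distinguishes, in water, on a C17 lipid.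
  - Two risky steps would replace one.

Key step: step 2

Assumption: 1, 2 and 7 are taken as catalogue chemicals, 2 in high enantiomeric purity. Locant C-k in the heptadecynol names corresponds to side-chain locant C-(18 − k)′.

## Route

Step 1
Reactants: 1 tetradec-1-yne; 2 (S)-propylene oxide [(2S)-2-methyloxirane]
Product: 4 (2S)-heptadec-4-yn-2-ol, via lithium tetradec-1-ynide 3 (not isolated)
Conditions: n-BuLi, THF, −78 °C; BF3·OEt2, −78 °C; then 2, −78 °C; H2O quench
Reagents that add atoms: none
Why: Yamaguchi–Hirao alkynylation, in which the acetylide 3 opens the BF3-activated epoxide by SN2 attack at the unsubstituted CH2 carbon and forms C14′–C15′. The C–O bond at the stereocentre is not broken, so the S configuration of 2 is carried into 4 unchanged, and the descriptor stays S because CH2–C≡C outranks CH3.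

Step 2
Reactants: 4 (2S)-heptadec-4-yn-2-ol
Product: 6 (2S)-heptadec-16-yn-2-ol, via dipotassium alkoxide acetylide 5 (not isolated)
Conditions: KH (5 equiv), H2N(CH2)3NH2, rt (forms potassium 3-aminopropylamide); 4 in a little THF, 0 °C to rt; then H2O, 0 °C
Reagents that add atoms: none
Why: This is the alkyne zipper reaction, the base-mediated contra-thermodynamic isomerisation of an internal to a terminal alkyne with potassium 3-aminopropylamide. The base first converts the hydroxyl group into its potassium alkoxide, then removes a propargylic proton and hands a proton back to the far alkyne carbon through the second nitrogen of the same diamine, so that alkyne and allene isomers interconvert by successive 1,3-proton shifts and the unsaturation performs a random walk along the chain. All internal positions are close in energy, but only the C1′≡C2′ isomer has an sp C–H bond that the amide deprotonates irreversibly, and the acetylide 5 so formed drains the whole equilibrium to that end; water then gives 6. The selectivity needed is one of direction and is secured by the substrate: towards C16′ the walk ends at C15′, because the carbinol carbon bears the negatively charged oxygen and its C–H bond is therefore not acidic, whereas towards C1′ twelve unbranched, heteroatom-free positions offer no obstacle and no second sink. No ring is closed, no skeletal bond is formed and no stereocentre is created; C16′ keeps the S configuration of 2 because none of its four bonds takes part. The closest known cases are zipper isomerisations of enantioenriched secondary propargylic and homopropargylic alcohols and of C16 to C22 alkynols, for which migration over ten and more positions and retention at the carbinol carbon are established behaviour. What the step wins is the 1,16-relationship of the two handles: the unactivated methyl end of a monofunctional C14 hydrocarbon becomes the nucleophile for step 3.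

Step 3
Reactants: 6 (2S)-heptadec-16-yn-2-ol; 7 1,3-bis(benzyloxy)-5-bromobenzene
Product: 8 (2S)-17-[3,5-bis(benzyloxy)phenyl]heptadec-16-yn-2-ol
Conditions: PdCl2(PPh3)2 (cat.), CuI (cat.), Et3N, DMF, 80 °C, Ar
Reagents that add atoms: none
Why: Sonogashira coupling forms the C5(ring)–C1′ bond; both benzyloxy groups stand meta to bromine and should not retard oxidative addition, and a free secondary alcohol is inert to Pd/Cu/amine. Internal alkyne isomers that might survive step 2 cannot form a copper acetylide, so this step also acts as a chemical filter.

Step 4
Reactants: 8 (2S)-17-[3,5-bis(benzyloxy)phenyl]heptadec-16-yn-2-ol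
Product: 9 Hansfordiol A, (S)-5-(16-hydroxyheptadecyl)benzene-1,3-diol
Conditions: H2 (1–3 bar), 10% Pd/C, EtOAc/EtOH, rt to 40 °C
Reagents that add atoms: none
Why: Heterogeneous catalytic hydrogenation saturates the aryl alkyne to C1′H2–C2′H2 and hydrogenolyses both benzyl aryl ethers in the same operation. The isolated alcohol at C16′ is neither benzylic nor allylic, so its C–O bond and S configuration should be untouched.

## Compound list

1 | tetradec-1-yne | C#CCCCCCCCCCCCC | starting material
2 | (S)-propylene oxide, (2S)-2-methyloxirane | C[C@H]1CO1 | starting material
3 | lithium tetradec-1-ynide | [Li]C#CCCCCCCCCCCCC | intermediate (not isolated)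
4 | (2S)-heptadec-4-yn-2-ol | C[C@H](O)CC#CCCCCCCCCCCCC | intermediate
5 | dipotassium salt of (2S)-heptadec-16-yn-2-ol (alkoxide acetylide) | C[C@H]([O-])CCCCCCCCCCCCCC#[C-].[K+].[K+] | intermediate (not isolated)
6 | (2S)-heptadec-16-yn-2-ol | C[C@H](O)CCCCCCCCCCCCCC#C | intermediate
7 | 1,3-bis(benzyloxy)-5-bromobenzene | Brc1cc(OCc2ccccc2)cc(OCc2ccccc2)c1 | starting material
8 | (2S)-17-[3,5-bis(benzyloxy)phenyl]heptadec-16-yn-2-ol | C[C@H](O)CCCCCCCCCCCCCC#Cc1cc(OCc2ccccc2)cc(OCc2ccccc2)c1 | intermediate
9 | Hansfordiol A, (S)-5-(16-hydroxyheptadecyl)benzene-1,3-diol | C[C@H](O)CCCCCCCCCCCCCCCc1cc(O)cc(O)c1 | target

## Step count and least certain steps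

Total step count: 4. Longest linear sequence: 4 (1/2 → 4 → 6 → 8 → 9). Compound 7 enters in step 3 as purchased.

**Step 2 (key step).** The most likely failure is an incomplete walk.

- The superbase may be consumed by traces of moisture, or the potassium alkoxide of the C17 chain may aggregate and leave the solution.
- The migration would then stop at a statistical spread of internal alkyne and allene positions that behave like the product on silica.
- Part of this risk is buffered, since only a terminal alkyne can react in step 3. Silver-nitrate-impregnated silica should also separate terminal from internal isomers.
- The configurational purity of 6 should be checked at this stage by derivatisation with a chiral acid.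

The fallback gives up the isomerisation and buys the two ends separately. It sets out from 2 and comes back at 6. Commercial lithium (trimethylsilyl)acetylide is monoalkylated with an excess of 1,12-dibromododecane in THF/DMPU to give (14-bromotetradec-1-yn-1-yl)trimethylsilane F1. Magnesium insertion gives [14-(trimethylsilyl)tetradec-13-yn-1-yl]magnesium bromide F2. This reagent opens 2 at its CH2 carbon under copper(I) catalysis to give (2S)-17-(trimethylsilyl)heptadec-16-yn-2-ol F3. K2CO3 in MeOH removes silicon and delivers 6. The price is three steps in place of two and one statistical monoalkylation.

**Step 3.** Slow oxidative addition of the aryl bromide would let the copper-mediated oxidative dimerisation of the alkyne (Glaser coupling) compete. That would consume the more valuable partner, and traces of oxygen would aggravate it.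

The fallback changes the bond construction from sp–sp2 to sp2–sp2 with boron on the chain. It sets out from 6 and comes back at 9. Copper-catalysed borylcupration–protonation of 6 with B2pin2 and MeOH tolerates the free alcohol. It gives (2S,16E)-17-(4,4,5,5-tetramethyl-1,3,2-dioxaborolan-2-yl)heptadec-16-en-2-ol F4. Suzuki–Miyaura coupling of F4 with 7 (Pd(dppf)Cl2, K2CO3, dioxane/H2O, 80 °C) gives (2S,16E)-17-[3,5-bis(benzyloxy)phenyl]heptadec-16-en-2-ol F5. Hydrogenation under the conditions of step 4 turns F5 into 9.

**Step 1.** The Lewis acid may polymerise or rearrange the volatile epoxide before the acetylide attacks. Premature warming may also tie the acetylide up on boron. Both processes lower conversion, though not configurational purity.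

The fallback forms the bond on the other flank of the alkyne (C12′–C13′) and needs no Lewis acid. It sets out from 2 and comes back at 4. Compound 2 is opened by lithium acetylide–ethylenediamine complex in DMSO to give (2S)-pent-4-yn-2-ol F6. Two equivalents of n-BuLi in THF/DMPU convert F6 into its dilithium alkoxide acetylide F7. F7 is alkylated at carbon by 1-bromododecane to give 4.

## Further compounds

F1 | step 2 | (14-bromotetradec-1-yn-1-yl)trimethylsilane | C[Si](C)(C)C#CCCCCCCCCCCCCBr
F2 | step 2 | [14-(trimethylsilyl)tetradec-13-yn-1-yl]magnesium bromide | C[Si](C)(C)C#CCCCCCCCCCCCC[Mg]Br
F3 | step 2 | (2S)-17-(trimethylsilyl)heptadec-16-yn-2-ol | C[C@H](O)CCCCCCCCCCCCCC#C[Si](C)(C)C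
F4 | step 3 | (2S,16E)-17-(4,4,5,5-tetramethyl-1,3,2-dioxaborolan-2-yl)heptadec-16-en-2-ol | C[C@H](O)CCCCCCCCCCCCC/C=C/B1OC(C)(C)C(C)(C)O1
F5 | step 3 | (2S,16E)-17-[3,5-bis(benzyloxy)phenyl]heptadec-16-en-2-ol | C[C@H](O)CCCCCCCCCCCCC/C=C/c1cc(OCc2ccccc2)cc(OCc2ccccc2)c1
F6 | step 1 | (2S)-pent-4-yn-2-ol | C[C@H](O)CC#C
F7 | step 1 | dilithium salt of (2S)-pent-4-yn-2-ol (alkoxide acetylide) | C[C@H]([O-])CC#[C-].[Li+].[Li+]
A1 | alternative 1 | 3,5-bis(benzyloxy)benzaldehyde | O=Cc1cc(OCc2ccccc2)cc(OCc2ccccc2)c1
A2 | alternative 1 | [(15S)-15-hydroxyhexadecyl]triphenylphosphonium bromide | C[C@H](O)CCCCCCCCCCCCCC[P+](c1ccccc1)(c1ccccc1)c1ccccc1.[Br-]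
A3 | alternative 1 | (2S)-17-[3,5-bis(benzyloxy)phenyl]heptadec-16-en-2-ol (E/Z mixture) | C[C@H](O)CCCCCCCCCCCCCC=Cc1cc(OCc2ccccc2)cc(OCc2ccccc2)c1
A4 | alternative 2 | 15-[3,5-bis(benzyloxy)phenyl]-15-oxopentadecanoic acid | OC(=O)CCCCCCCCCCCCCC(=O)c1cc(OCc2ccccc2)cc(OCc2ccccc2)c1
A5 | alternative 2 | (3S)-3-[(tert-butyldimethylsilyl)oxy]butanoic acid | C[C@H](O[Si](C)(C)C(C)(C)C)CC(=O)O
A6 | alternative 2 | (16S)-1-[3,5-bis(benzyloxy)phenyl]-16-[(tert-butyldimethylsilyl)oxy]heptadecan-1-one | C[C@H](O[Si](C)(C)C(C)(C)C)CCCCCCCCCCCCCCC(=O)c1cc(OCc2ccccc2)cc(OCc2ccccc2)c1
A7 | alternative 3 | 1-[3,5-bis(benzyloxy)phenyl]cyclopentadecan-1-ol | OC1(CCCCCCCCCCCCCC1)c2cc(OCc3ccccc3)cc(OCc3ccccc3)c2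
A8 | alternative 3 | 1-[3,5-bis(benzyloxy)phenyl]heptadecane-1,16-dione | CC(=O)CCCCCCCCCCCCCCC(=O)c1cc(OCc2ccccc2)cc(OCc2ccccc2)c1
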